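Readings and results are simulated with made-up constants.

The pitfall in repeating this run is to wait for more target. Monday's target reads 8.9%, 10.0% and 9.0% of the substrate charged at 6.00 min, 8.00 min and 10.0 min, and the mean of those plateau readings is a fraction 9.30%.

| flask | substrate | reagent in the second phase | remark | time | volume of the second phase over the first |
|---|---|---|---|---|---|
| Monday's | 0.15 M | 0.33 M | run made earlier |  |  |
| flask | 0.30 M | 0.330 M |  | 30 min | 0.50 |

Monday's run (percent of the substrate charged)

| time / min | target / % | substrate / % |
|---|---|---|
| 1.33 | 4.4 | 96.6 |
| 2.50 | 5.7 | 93.3 |
| 4.00 | 8.3 | 92.4 |
| 5.00 | 8.9 | 91.2 |
| 6.00 | 8.9 | 90.6 |
| 8.00 | 10.0 | 89.7 |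
| 10.0 | 9.0 | 90.1 |

(readings scatter by 0.5 percentage points)

- in the second phase: reagent in the second phase; everything else is in the first
- charges count per volume of the first phase; a concentration in a rate is the amount of a species over the volume of its own phase; every rate counts per litre of the first phase
- the earlier runs hold the two phases in the same ratio of volumes as the flask asked about

* amount of target at 30 min, in percent of the substrate charged
* the change that raises the amount of target at 30 min, in percent of the substrate charged most ("none" if none brings more than 2 percentage points) (spring / noon / none)
* amount of target at 30 min, in percent of the substrate charged, after spring

- spring: doubling the amount of reagent in the second phase, all else as stated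
- noon: doubling the transfer coefficient of the reagent in the second phase, all else as stated

Taken one for one, target at that mean reading has drawn just 4.23% of the reagent charged, so the plateau can't be read as reagent used up on substrate. Either a balance or a loss of reagent elsewhere could stop it, and my reckoning needn't choose. Fold the plateau into the exposure 0.0976, the natural logarithm of the substrate charged over the substrate not turned into target. I take the substrate to be pseudo-first-order, so that a given reagent charge takes a fixed fraction of it, while I let the exposure grow in step with the reagent.

The flask has Monday's reagent, so I keep the exposure and get 9.30%. Spring doubles it and gives 17.7%. Monday's readings have levelled by 8.00 min, sooner than the asked 30 min, so I expect nothing from noon. Is one number enough? The flask's draw is 8.45%, still small, but Monday tested a single reagent charge.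

The forecast gives 9.5%, spring and 17.5%, holding that “Thirty minutes is ample to reach equilibrium”.

The flask gives 9.11%. Spring changes it by 6.4 percentage points to 15.5%, and noon by −0.015 points.

    reagent in the reaction phase + target → over-reacted product (k = 0.00380 /M/s)
    substrate + reagent in the reaction phase → target (k = 0.00290 /M/s)
    reagent in the reaction phase ⇌ reagent in the second phase, rate k3*([reagent in the reaction phase] - [reagent in the second phase]/K3) per volume of the first phase (partition coefficient = 0.410, kL = 0.0230 /s)
    2 reagent in the reaction phase → self-condensation product (k = 0.00220 /M/s)
    reagent in the reaction phase → decomposed reagent (k = 0.00790 /s)

At 0.114 min in the flask, reagent in the reaction phase goes to decomposed reagent 9.1 times as fast as it goes to target. At 30.0 min the flask's decomposed reagent stands at 84.6% of the reagent charged, and its reagent in the second phase at 0% of its own charge. The flask's exposure is 0.0955, against the 0.0976 taken from Monday's readings. In a neighbouring flask with 1.2 M of substrate, keeping 0.0976 would draw 33.8% of the reagent charged, and that neighbour gives 7.29%, an exposure of 0.0757.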